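## The problem

Target 14 is a flavonol: benzene ring A is fused to the 4-pyranone ring C across C4a–C8a, and the ring B aryl group sits on C2. It has no stereocentre, so nothing has to be controlled in space. The one stereogenic carbon met on the way, the enolisable α-carbon of keto ester 5, is racemic by nature and ends as the sp2 carbon C3. The real task is to sort five oxygen atoms into three states: acetate at C3, free hydroxyl at C5, and hydrogen sulfate esters at C7, C3' and C4'. Two of these functions are fragile. Aryl sulfate monoesters are cleaved by acid and make every intermediate a water-soluble polyanion, so they must follow all acidic steps, while the C3 acetate is an enol ester that bases and nucleophiles remove, so it must come very late. The C3 oxygen therefore has to be distinguishable from the other four from the moment it enters, which argues for bringing it in on its own building block under its own mask. What makes a short route possible is ring A: O1 on C8a, the C5 hydroxyl and the C7 oxygen are mutually meta, the pattern of phloroglucinol 6, in which every ring C–H is flanked by equivalent hydroxyls, so any C–H/O–H pair can become C4a/C8a. In addition, the C5 hydroxyl of the finished chromone is held to the C4 carbonyl by a six-membered hydrogen bond and resists sulfation and mild acylation, so it needs no protecting group.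

## Retrosynthesis

**14 ⇒ 13 (acyl C–O bond at C3).** The acetate is the most labile group and is cut first, leaving trisulfate 13 with only the C3 and C5 hydroxyls free. Placing sulfation after acetylation instead would need a second, orthogonal set of protecting groups on the C7, C3' and C4' oxygens and several more steps. The forward reaction must acylate C3–OH and spare the chelated C5–OH in the presence of three sulfate anions.

**13 ⇒ 12 (benzyl C–O bond at C3).** The C3 oxygen is traced back to a benzyl ether. Benzyl is chosen because it survives heat, aqueous acid and sulfation, and is removed by neutral hydrogenolysis, which aryl sulfates tolerate. The forward step must cleave one benzyl ether without reducing the pyranone or losing sulfate.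

**12 ⇒ 11 (three S–O bonds).** All three sulfates are removed together, giving tetrol 11, a neutral compound that can still be purified on silica. No protecting group is spent on C5, because chelation differentiates it. The forward step must drive three phenols, two of them vicinal, to complete sulfation.

**11 ⇒ 10 (two ketal C–O bonds).** The ring B catechol is masked as a diphenylmethylene ketal. Unlike benzyl ethers on ring B, this ketal is orthogonal to the C3 benzyl ether: aqueous acid removes it and leaves benzyl alone. The acid step falls before any sulfate exists.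

**10 ⇒ 5 + 6 (C4a–C4 and O1–C2; ring C).** Cutting both bonds that join ring A to the three-carbon unit gives phloroglucinol 6 and α-benzyloxy β-keto ester 5, through acylketene 7, diketone 8 and hemiketal 9 in the forward sense. Cuts at C2–C3 or C3–C4 would leave a ring A fragment that is itself unsymmetrical and must be made. This cut removes one ring and two skeletal bonds at once and leaves a symmetrical commercial triol. The forward reaction must acylate at carbon and close to the chromone, not the coumarin.

**5 ⇒ 3 + 4 (bond between the future C2 and C3).** The keto ester is cut between its α-carbon and the aryl ketone carbon, giving aryl ester 3 and glycolate ester 4, which already carries the benzylated C3 oxygen. The alternative, oxidising an unsubstituted aroylacetate at its α-carbon, costs two more steps and is kept in reserve. The forward step is an ester enolate acylation with a non-enolisable partner.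

**3 ⇒ 1 + 2 (two ketal C–O bonds).** Ester 3 comes from methyl 3,4-dihydroxybenzoate 1 and dichlorodiphenylmethane 2 by thermal ketalisation.

## Roads not taken

**Alternative 1:** The cut is the C3–C4 bond at the dihydroflavonol level, which opens ring C to dialdehyde A2, a ring A aryl aldehyde tethered through O1 to an α-aryl acetaldehyde. Forward, a thiazolium-derived carbene generated with DBU would turn the ring A formyl group into an acyl anion equivalent that adds to the aliphatic formyl group, closing ring C as racemic trans-3-hydroxyflavanone A1.
- Merits: the conditions are mild, metal-free and catalytic. A1 emerges with C3–OH as the only free hydroxyl of a perbenzylated molecule, so C3 could be acetylated before one global hydrogenolysis and sulfation would be the last operation on a neutral substrate. In this respect the road is better than the chosen one, which must acetylate a trisulfate salt.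
- Weak points: A1 is two hydrogens too rich, so C2–C3 must be dehydrogenated and both new stereocentres are discarded. The acyl anion has to form at a formyl group flanked by two ortho oxygens, while the more accessible aliphatic formyl group can take that role and invert the polarity of the coupling. The α-aryl, α-aryloxy aldehyde of A2 is highly enolisable and under DBU can close by intramolecular aldol addition to a five-membered ring. A2 itself requires desymmetrisation and selective benzylation of 6 and the release of one aldehyde in the presence of another.
- Comparison: against the cleaner endgame, the chosen plan assembles the complete flavonol core at the correct oxidation level in three steps from bulk chemicals, with no competition between two aldehydes.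

**Alternative 2:** Here ring A is built, not bought: four bonds (C8–C8a, C7–C8, C5–C6, C4a–C5) are cut, leading to pyranonyl diazo ketone A4 and silyloxyalkyne A5. Forward, irradiation of A4 triggers a Wolff rearrangement; [2+2] cycloaddition with A5, four-electron ring opening and six-electron ring closure on heating would give phenol A3 (Danheiser benzannulation).
- Merits: A3 has exactly the differentiation the target needs: acetate in place at C3, the C5 hydroxyl set free by the annulation itself, and the three sulfation sites as silyl ethers. Desilylation and sulfation would finish the synthesis. On protecting-group logic this is the most elegant of the four roads, and its endgame is shorter than the four steps of the chosen plan.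
- Weak points: it constructs a benzene ring that is commercially available with the right oxygen pattern. A4 is a fully substituted 4-pyranone acid derivative that needs arylation and acyloxylation of the heterocycle, an acid chloride and diazomethane, and would on any reasonable count take more steps than the whole chosen route. The 4-pyranone and aryl enol acetate chromophores of A4 have photochemistry of their own. The π bond that must enter the electrocyclic closure belongs to an electron-poor, partly aromatic vinylogous ester. Fluoride removal of three aryl silyl ethers beside an enol acetate invites acetate cleavage.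
- Comparison: the chosen plan sets against the better endgame a much shorter route without diazo compounds or photochemistry, and a key step used on its native substrate class.

**Alternative 3:** The same two bonds are cut as in the chosen plan, C4a–C4 and O1–C2, but ring A enters as aryne A9, released by fluoride from silyl triflate A8, and the three-carbon unit as β-chloroacrylic acid A7. Forward, CsF sets A9 free, the carboxylate of A7 adds at C8a, the aryl anion at C4a takes the acyl carbon, and the liberated phenoxide displaces chloride at C2 by addition–elimination to give flavone A6.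
- Merits: the reaction runs near ambient temperature instead of in a melt at 240 °C. The alkoxy group next to the aryne directs the regiochemistry. The C3 allyl ether is orthogonal to the four benzyl ethers, so deallylation with Pd(PPh3)4, acetylation, hydrogenolysis and a closing sulfation would again avoid acetylating a trisulfate. On conditions and on the order of the last steps this road is better.
- Weak points: several steps are spent converting symmetrical 6 into unsymmetrical A8 to obtain a regiochemical result that symmetry gives for free. A7 needs a Claisen condensation like step 2 followed by chlorination and saponification, so it is strictly longer to make than 5. The tetrasubstituted chloroalkene is hindered in the final closure. Protonation of the aryl anion before acyl transfer, leaving simple O-arylation, is the usual failure of such insertions.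
- Comparison: the chosen plan sets against this roughly half the step count, no protecting groups on ring A, and 6 used as bought.

Key step: step 3

Assumption: sulfated compounds 12, 13 and 14 are drawn and named as free sulfuric acid monoesters; they would be handled as sodium or tetrabutylammonium salts after counter-ion exchange, and the acid form of 14 would be released only at the end on a cation-exchange resin in the H+ form.

## Route

Step 1
Reactants: 1 methyl 3,4-dihydroxybenzoate; 2 dichlorodiphenylmethane
Product: 3 methyl 2,2-diphenyl-1,3-benzodioxole-5-carboxylate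
Conditions: neat, 175 °C, N2 stream
Reagents that add atoms: none
Why: Thermal ketalisation of a catechol with a gem-dichloride (double substitution through the diaryl-stabilised chlorocarbenium ion); the five-membered benzodioxole closes readily, HCl leaves as gas and the methyl ester is untouched.

Step 2
Reactants: 3 methyl 2,2-diphenyl-1,3-benzodioxole-5-carboxylate; 4 ethyl 2-(benzyloxy)acetate
Product: 5 racemic ethyl 2-(benzyloxy)-3-(2,2-diphenyl-1,3-benzodioxol-5-yl)-3-oxopropanoate
Conditions: LiN(SiMe3)2 (3 equiv), THF, −78 °C, 4 first then 3, to 0 °C; aq. NH4Cl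
Reagents that add atoms: none
Why: Crossed Claisen condensation: 4 is fully enolised before the non-enolisable ester 3 is added, so self-condensation has no neutral partner, and the surplus base converts 5 into its stabilised enolate, which pulls the equilibrium forward; the α-centre forms racemic and stays enolisable.

Step 3
Reactants: 5 racemic ethyl 2-(benzyloxy)-3-(2,2-diphenyl-1,3-benzodioxol-5-yl)-3-oxopropanoate; 6 phloroglucinol
Product: 10 3-(benzyloxy)-2-(2,2-diphenyl-1,3-benzodioxol-5-yl)-5,7-dihydroxy-4H-chromen-4-one, via acylketene 7 (not isolated), via aryl diketone 8 (not isolated), via cyclic hemiketal 9 (not isolated)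
Conditions: 6 (2 equiv, anhydrous), neat melt, 240–250 °C, N2 stream, EtOH and H2O distilled off
Reagents that add atoms: none
Why: Mentzer pyrone synthesis, the uncatalysed thermal relative of the Simonis chromone synthesis, in its α-substituted form that leads to 3-substituted chromones. The enol of 5 expels ethanol through a six-membered transition state to give acylketene 7, and a ring carbon of 6 attacks the ketene carbon (C4a–C4) to give, after tautomerisation, aryl diketone 8; O-acylation of 6, should it compete, is reversible through the same ketene at this temperature, whereas C-acylation is not. The hydroxyl ortho to the new acyl group then adds to the aryl ketone carbonyl in a 6-exo-trig closure (O1–C2) to give hemiketal 9, and loss of water, driven by formation of the aromatic, internally hydrogen-bonded 4-pyranone, gives 10. No stereocentre survives: the labile centre of 5 and the hemiketal carbon of 9 both become sp2 on dehydration. The selectivity that matters is chromone against coumarin: the Pechmann path needs acid to make the ring carbon attack the ketone, and here there is no acid, the ketone is a conjugated, α-alkoxy-hindered aryl ketone, and the ketene is by far the stronger electrophile. Regiochemistry on ring A does not arise because the three C–H/O–H pairs of 6 are identical, and the first acylation deactivates the ring towards a second one, which the excess of 6 suppresses further. Benzyl ether and diphenylmethylene ketal have no low-energy pathway under neutral conditions, and a ketal lost to the water of reaction would merely deliver 11 one step early.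

Step 4
Reactants: 10 3-(benzyloxy)-2-(2,2-diphenyl-1,3-benzodioxol-5-yl)-5,7-dihydroxy-4H-chromen-4-one
Product: 11 3-(benzyloxy)-2-(3,4-dihydroxyphenyl)-5,7-dihydroxy-4H-chromen-4-one (3-O-benzylquercetin)
Conditions: AcOH/H2O (4:1), reflux
Reagents that add atoms: none
Why: Acid-catalysed ketal hydrolysis through the diaryl-stabilised oxocarbenium ion; the C3 benzyl ether has no comparably stabilised cleavage path in aqueous acetic acid and is retained.

Step 5
Reactants: 11 3-(benzyloxy)-2-(3,4-dihydroxyphenyl)-5,7-dihydroxy-4H-chromen-4-one
Product: 12 3-(benzyloxy)-5-hydroxy-4-oxo-2-[3,4-bis(sulfooxy)phenyl]-4H-chromen-7-yl hydrogen sulfate (3-O-benzylquercetin 7,3',4'-tri-O-sulfate)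
Conditions: SO3·pyridine (excess), pyridine, 60 °C
Reagents that add atoms: sulfur trioxide–pyridine complex, O=S(=O)([O-])[n+]1ccccc1
Why: O-Sulfation of phenols with an SO3–amine complex; the C5 hydroxyl is locked in its hydrogen bond to the C4 carbonyl and is the least nucleophilic oxygen, so excess reagent should drive C7, C3' and C4' to completion without touching it, C3 being blocked as the benzyl ether.

Step 6
Reactants: 12 3-O-benzylquercetin 7,3',4'-tri-O-sulfate
Product: 13 3,5-dihydroxy-4-oxo-2-[3,4-bis(sulfooxy)phenyl]-4H-chromen-7-yl hydrogen sulfate (quercetin 7,3',4'-tri-O-sulfate)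
Conditions: H2 (1 atm), Pd/C, MeOH/H2O, rt
Reagents that add atoms: none
Why: Catalytic hydrogenolysis of a benzyl ether; aryl sulfate monoester anions are inert to H2 over palladium in neutral aqueous methanol, and the tetrasubstituted C2=C3 bond of the pyranone is not reduced at one atmosphere and room temperature.

Step 7
Reactants: 13 quercetin 7,3',4'-tri-O-sulfate
Product: 14 5-hydroxy-4-oxo-7-(sulfooxy)-2-[3,4-bis(sulfooxy)phenyl]-4H-chromen-3-yl acetate
Conditions: Ac2O (1.2 equiv), pyridine/DMF, 0 °C
Reagents that add atoms: acetic anhydride, CC(=O)OC(C)=O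
Why: Pyridine-mediated O-acetylation; the C3 hydroxyl sits in a weaker five-membered hydrogen bond and acylates well before the strongly chelated C5 hydroxyl, and sulfate monoester anions are too weakly nucleophilic to be acylated durably (a mixed anhydride, if formed, reverts by attack at the acetyl carbon), so limiting Ac2O at 0 °C should stop at the monoacetate.

## Compound list

1 | methyl 3,4-dihydroxybenzoate | COC(=O)c1ccc(O)c(O)c1 | starting material
2 | dichlorodiphenylmethane | ClC(Cl)(c1ccccc1)c1ccccc1 | starting material
3 | methyl 2,2-diphenyl-1,3-benzodioxole-5-carboxylate | COC(=O)c1ccc2OC(c3ccccc3)(c3ccccc3)Oc2c1 | intermediate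
4 | ethyl 2-(benzyloxy)acetate | CCOC(=O)COCc1ccccc1 | starting material
5 | racemic ethyl 2-(benzyloxy)-3-(2,2-diphenyl-1,3-benzodioxol-5-yl)-3-oxopropanoate (enolisable centre; one enantiomer drawn) | CCOC(=O)[C@H](OCc1ccccc1)C(=O)c1ccc2OC(c3ccccc3)(c3ccccc3)Oc2c1 | intermediate
6 | phloroglucinol (benzene-1,3,5-triol) | Oc1cc(O)cc(O)c1 | starting material
7 | 2-(benzyloxy)-3-(2,2-diphenyl-1,3-benzodioxol-5-yl)-3-oxoprop-1-en-1-one (acylketene; not isolated) | O=C=C(OCc1ccccc1)C(=O)c1ccc2OC(c3ccccc3)(c3ccccc3)Oc2c1 | intermediate
8 | racemic 2-(benzyloxy)-1-(2,2-diphenyl-1,3-benzodioxol-5-yl)-3-(2,4,6-trihydroxyphenyl)propane-1,3-dione (not isolated; one enantiomer drawn) | O=C(c1c(O)cc(O)cc1O)[C@H](OCc1ccccc1)C(=O)c1ccc2OC(c3ccccc3)(c3ccccc3)Oc2c1 | intermediate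
9 | 3-(benzyloxy)-2-(2,2-diphenyl-1,3-benzodioxol-5-yl)-2,5,7-trihydroxychroman-4-one (hemiketal; not isolated; racemic mixture of diastereomers, configuration not defined) | O=C1c2c(O)cc(O)cc2OC(O)(c2ccc3OC(c4ccccc4)(c4ccccc4)Oc3c2)C1OCc1ccccc1 | intermediate
10 | 3-(benzyloxy)-2-(2,2-diphenyl-1,3-benzodioxol-5-yl)-5,7-dihydroxy-4H-chromen-4-one | O=c1c(OCc2ccccc2)c(-c2ccc3OC(c4ccccc4)(c4ccccc4)Oc3c2)oc2cc(O)cc(O)c12 | intermediate
11 | 3-(benzyloxy)-2-(3,4-dihydroxyphenyl)-5,7-dihydroxy-4H-chromen-4-one (3-O-benzylquercetin) | O=c1c(OCc2ccccc2)c(-c2ccc(O)c(O)c2)oc2cc(O)cc(O)c12 | intermediate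
12 | 3-(benzyloxy)-5-hydroxy-4-oxo-2-[3,4-bis(sulfooxy)phenyl]-4H-chromen-7-yl hydrogen sulfate | O=c1c(OCc2ccccc2)c(-c2ccc(OS(=O)(=O)O)c(OS(=O)(=O)O)c2)oc2cc(OS(=O)(=O)O)cc(O)c12 | intermediate
13 | 3,5-dihydroxy-4-oxo-2-[3,4-bis(sulfooxy)phenyl]-4H-chromen-7-yl hydrogen sulfate (quercetin 7,3',4'-tri-O-sulfate) | O=c1c(O)c(-c2ccc(OS(=O)(=O)O)c(OS(=O)(=O)O)c2)oc2cc(OS(=O)(=O)O)cc(O)c12 | intermediate
14 | 5-hydroxy-4-oxo-7-(sulfooxy)-2-[3,4-bis(sulfooxy)phenyl]-4H-chromen-3-yl acetate | CC(=O)Oc1c(-c2ccc(OS(=O)(=O)O)c(OS(=O)(=O)O)c2)oc2cc(OS(=O)(=O)O)cc(O)c2c1=O | target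

## Step count and least certain steps

Total step count: 7. Longest linear sequence: 7 steps (1 → 3 → 5 → 10 → 11 → 12 → 13 → 14); 2, 4 and 6 enter as purchased materials.

**Step 3 (key step).** The most likely failure is consumption of the keto ester by paths other than C-acylation before ring C closes:
- Pechmann-type closure at the ketone to the isomeric coumarin;
- cleavage of the 1,3-dicarbonyl unit by the water and ethanol set free;
- retro-ene loss of the benzyl group from the α-benzyloxy ketone at 240 °C.

The fallback replaces the thermal union by an Allan–Robinson condensation; it sets out from 6 and 3 and returns at 10. Houben–Hoesch acylation of 6 with benzyloxyacetonitrile (ZnCl2, HCl, Et2O, 0 °C, then hot water) would give 2-(benzyloxy)-1-(2,4,6-trihydroxyphenyl)ethan-1-one F1. Ester 3 would be saponified (LiOH, THF/H2O) to 2,2-diphenyl-1,3-benzodioxole-5-carboxylic acid F2 and dehydrated with DCC to 2,2-diphenyl-1,3-benzodioxole-5-carboxylic anhydride F3. Heating F1 with F3 and Et3N at about 160 °C should give, by O-aroylation, Baker–Venkataraman acyl shift and ring closure, the flavone as its 7-O-aroyl ester, 3-(benzyloxy)-2-(2,2-diphenyl-1,3-benzodioxol-5-yl)-5-hydroxy-4-oxo-4H-chromen-7-yl 2,2-diphenyl-1,3-benzodioxole-5-carboxylate F4. Cleaving this ester with KOH in aqueous ethanol would return to the route at 10.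

**Step 7.** The most likely failure is acetyl transfer that does not stop at C3 once excess reagent is present, or hydrolytic loss of the new enol acetate while the polar salt is isolated. The fallback moves acetylation ahead of sulfation on neutral, chromatographable compounds; it sets out from 11 and returns at 14.
- Silylation of the three unchelated phenols (TBSCl, imidazole, DMF) would give 3-(benzyloxy)-7-(tert-butyldimethylsilyloxy)-2-[3,4-bis(tert-butyldimethylsilyloxy)phenyl]-5-hydroxy-4H-chromen-4-one F5.
- Hydrogenolysis (H2, Pd/C, EtOAc) would give 7-(tert-butyldimethylsilyloxy)-2-[3,4-bis(tert-butyldimethylsilyloxy)phenyl]-3,5-dihydroxy-4H-chromen-4-one F6.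
- Ac2O in pyridine would give 7-(tert-butyldimethylsilyloxy)-2-[3,4-bis(tert-butyldimethylsilyloxy)phenyl]-5-hydroxy-4-oxo-4H-chromen-3-yl acetate F7.
- Acidic fluoride (HF·pyridine, THF, 0 °C), which leaves the enol acetate alone, would give 2-(3,4-dihydroxyphenyl)-5,7-dihydroxy-4-oxo-4H-chromen-3-yl acetate (quercetin 3-acetate) F8.
- Sulfation of F8 with SO3·pyridine in DMF would give 14 directly.

**Step 5.** The most likely failure is incomplete sulfation of ring B, where the second sulfate must be placed beside an already anionic neighbour, leaving partially sulfated salts that are hard to separate. The fallback introduces the sulfates as neutral diesters; it sets out from 11 and returns at 12. Reaction with 2,2,2-trichloroethyl chlorosulfate (Et3N, DMAP, THF, 0 °C) would give 3-(benzyloxy)-5-hydroxy-4-oxo-2-{3,4-bis[(2,2,2-trichloroethoxy)sulfonyloxy]phenyl}-4H-chromen-7-yl 2,2,2-trichloroethyl sulfate F9, which can be purified on silica. Reductive removal of the trichloroethyl groups (Zn, HCO2NH4, MeOH, rt) leaves the benzyl ether in place and gives 12.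

**Step 2.** The most likely failure is self-condensation of the glycolate enolate once neutral 4 is regenerated by proton transfer, together with slow addition to the electron-rich benzoate 3. The fallback forms the C–O bond of the benzyl ether after the carbon skeleton; it sets out from 3 and returns at 5.
- Claisen condensation of 3 with the lithium enolate of ethyl acetate (LiN(SiMe3)2, THF, −78 °C to rt) would give ethyl 3-(2,2-diphenyl-1,3-benzodioxol-5-yl)-3-oxopropanoate F10.
- Regitz diazo transfer (4-acetamidobenzenesulfonyl azide, Et3N, MeCN) would give ethyl 2-diazo-3-(2,2-diphenyl-1,3-benzodioxol-5-yl)-3-oxopropanoate F11.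
- Rh2(OAc)4-catalysed O–H insertion into benzyl alcohol (CH2Cl2, rt) would give 5.

## Further compounds

F1 | step 3 | 2-(benzyloxy)-1-(2,4,6-trihydroxyphenyl)ethan-1-one | O=C(COCc1ccccc1)c1c(O)cc(O)cc1O
F2 | step 3 | 2,2-diphenyl-1,3-benzodioxole-5-carboxylic acid | OC(=O)c1ccc2OC(c3ccccc3)(c3ccccc3)Oc2c1
F3 | step 3 | 2,2-diphenyl-1,3-benzodioxole-5-carboxylic anhydride | O=C(OC(=O)c1ccc2OC(c3ccccc3)(c3ccccc3)Oc2c1)c1ccc2OC(c3ccccc3)(c3ccccc3)Oc2c1
F4 | step 3 | 3-(benzyloxy)-2-(2,2-diphenyl-1,3-benzodioxol-5-yl)-5-hydroxy-4-oxo-4H-chromen-7-yl 2,2-diphenyl-1,3-benzodioxole-5-carboxylate | O=c1c(OCc2ccccc2)c(-c2ccc3OC(c4ccccc4)(c4ccccc4)Oc3c2)oc2cc(OC(=O)c3ccc4OC(c5ccccc5)(c5ccccc5)Oc4c3)cc(O)c12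
F5 | step 7 | 3-(benzyloxy)-7-(tert-butyldimethylsilyloxy)-2-[3,4-bis(tert-butyldimethylsilyloxy)phenyl]-5-hydroxy-4H-chromen-4-one | O=c1c(OCc2ccccc2)c(-c2ccc(O[Si](C)(C)C(C)(C)C)c(O[Si](C)(C)C(C)(C)C)c2)oc2cc(O[Si](C)(C)C(C)(C)C)cc(O)c12
F6 | step 7 | 7-(tert-butyldimethylsilyloxy)-2-[3,4-bis(tert-butyldimethylsilyloxy)phenyl]-3,5-dihydroxy-4H-chromen-4-one | O=c1c(O)c(-c2ccc(O[Si](C)(C)C(C)(C)C)c(O[Si](C)(C)C(C)(C)C)c2)oc2cc(O[Si](C)(C)C(C)(C)C)cc(O)c12
F7 | step 7 | 7-(tert-butyldimethylsilyloxy)-2-[3,4-bis(tert-butyldimethylsilyloxy)phenyl]-5-hydroxy-4-oxo-4H-chromen-3-yl acetate | CC(=O)Oc1c(-c2ccc(O[Si](C)(C)C(C)(C)C)c(O[Si](C)(C)C(C)(C)C)c2)oc2cc(O[Si](C)(C)C(C)(C)C)cc(O)c2c1=O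
F8 | step 7 | 2-(3,4-dihydroxyphenyl)-5,7-dihydroxy-4-oxo-4H-chromen-3-yl acetate (quercetin 3-acetate) | CC(=O)Oc1c(-c2ccc(O)c(O)c2)oc2cc(O)cc(O)c2c1=O
F9 | step 5 | 3-(benzyloxy)-5-hydroxy-4-oxo-2-{3,4-bis[(2,2,2-trichloroethoxy)sulfonyloxy]phenyl}-4H-chromen-7-yl 2,2,2-trichloroethyl sulfate | O=c1c(OCc2ccccc2)c(-c2ccc(OS(=O)(=O)OCC(Cl)(Cl)Cl)c(OS(=O)(=O)OCC(Cl)(Cl)Cl)c2)oc2cc(OS(=O)(=O)OCC(Cl)(Cl)Cl)cc(O)c12
F10 | step 2 | ethyl 3-(2,2-diphenyl-1,3-benzodioxol-5-yl)-3-oxopropanoate | CCOC(=O)CC(=O)c1ccc2OC(c3ccccc3)(c3ccccc3)Oc2c1
F11 | step 2 | ethyl 2-diazo-3-(2,2-diphenyl-1,3-benzodioxol-5-yl)-3-oxopropanoate | CCOC(=O)C(=[N+]=[N-])C(=O)c1ccc2OC(c3ccccc3)(c3ccccc3)Oc2c1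
A1 | alternative 1 | racemic trans-5,7-bis(benzyloxy)-2-[3,4-bis(benzyloxy)phenyl]-3-hydroxychroman-4-one (one enantiomer drawn) | c1cc(OCc2ccccc2)c(OCc2ccccc2)cc1[C@@H]1[C@H](C(=O)c2c(OCc3ccccc3)cc(OCc3ccccc3)cc2O1)O
A2 | alternative 1 | racemic 2-[3,4-bis(benzyloxy)phenyl]-2-[3,5-bis(benzyloxy)-2-formylphenoxy]acetaldehyde | O=CC(Oc1cc(OCc2ccccc2)cc(OCc2ccccc2)c1C=O)c1ccc(OCc2ccccc2)c(OCc2ccccc2)c1
A3 | alternative 2 | 2-[3,4-bis(tert-butyldimethylsilyloxy)phenyl]-5-hydroxy-4-oxo-7-(triisopropylsilyloxy)-4H-chromen-3-yl acetate | CC(=O)Oc1c(-c2ccc(O[Si](C)(C)C(C)(C)C)c(O[Si](C)(C)C(C)(C)C)c2)oc2cc(O[Si](C(C)C)(C(C)C)C(C)C)cc(O)c2c1=O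
A4 | alternative 2 | 6-(2-diazoacetyl)-2-[3,4-bis(tert-butyldimethylsilyloxy)phenyl]-4-oxo-4H-pyran-3-yl acetate | CC(=O)Oc1c(-c2ccc(O[Si](C)(C)C(C)(C)C)c(O[Si](C)(C)C(C)(C)C)c2)oc(C(=O)C=[N+]=[N-])cc1=O
A5 | alternative 2 | (triisopropylsilyloxy)ethyne | C#CO[Si](C(C)C)(C(C)C)C(C)C
A6 | alternative 3 | 3-(allyloxy)-5,7-bis(benzyloxy)-2-[3,4-bis(benzyloxy)phenyl]-4H-chromen-4-one | C=CCOc1c(-c2ccc(OCc3ccccc3)c(OCc3ccccc3)c2)oc2cc(OCc3ccccc3)cc(OCc3ccccc3)c2c1=O
A7 | alternative 3 | (Z)-2-(allyloxy)-3-[3,4-bis(benzyloxy)phenyl]-3-chloroprop-2-enoic acid | OC(=O)/C(OCC=C)=C(\c1ccc(OCc2ccccc2)c(OCc2ccccc2)c1)Cl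
A8 | alternative 3 | 3,5-bis(benzyloxy)-2-(trimethylsilyl)phenyl trifluoromethanesulfonate | C[Si](C)(C)c1c(OCc2ccccc2)cc(OCc2ccccc2)cc1OS(=O)(=O)C(F)(F)F
A9 | alternative 3 | 3,5-bis(benzyloxy)benzyne (1,2-didehydro-3,5-bis(benzyloxy)benzene) | C1#CC(OCc2ccccc2)=CC(OCc2ccccc2)=C1
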